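All runs come from a simulation with made-up constants, and the scatter is random.

Partner was the reagent I had to budget, so I started from the flasks, the earlier runs and the questions.

| flask | substrate | partner | temperature | remark | time |
|---|---|---|---|---|---|
| Tuesday's | 1.3 M | 3 M | −15 °C | run made earlier |  |
| Friday's | 1.3 M | 3 M | 35 °C | run made earlier |  |
| summer | 2.0 M | 3.00 M | 20 °C |  | 6.0 h |
| winter | 2.0 M | 3.00 M | −10 °C |  | 6.0 h |
| spring | 2.0 M | 3.00 M | 50 °C |  | 6.0 h |
| dusk | 2.0 M | 3.00 M | 80 °C |  | 6.0 h |

- Tuesday's (time / h: target / %, substrate / %): 2.50: 0.2, 99.2; 4.00: 1.2, 98.9; 6.00: 2.4, 97.9; 12.0: 3.5, 97.7; 15.0: 4.1, 95.6; 30.0: 6.7, 92.8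
- Friday's (time / h: target / %, substrate / %): 0.200: 8.9, 90.3; 0.333: 14.0, 85.0; 0.500: 20.7, 79.1; 1.00: 34.9, 65.2; 1.33: 40.6, 57.4; 2.50: 57.8, 40.9

(each reading ± 0.5 percentage points)

- which flask leads in amount of target, in percent of the substrate charged ("all alike" within 1.5 percentage points) (summer / winter / spring / dusk / all alike)
- how much target is there at the end, in percent of the substrate charged: summer
- how much target is there at the end, in percent of the substrate charged: winter
- how much target is there at the end, in percent of the substrate charged: spring
- how much target is there at the end, in percent of the substrate charged: dusk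

- what may be going on: substrate + partner -> target; substrate + 2 partner -> side product; partner -> decomposed reagent

In Friday's run, ln of the substrate share fell at 0.469 h⁻¹ up to 0.500 h, then at 0.311 h⁻¹ between 1.00 h and 2.50 h. That rate is k, the making's second-order constant, times partner, so k read 0.00261 L mol⁻¹ min⁻¹ near the start. Partner itself was therefore shrinking at a specific rate s of 0.274 h⁻¹. Making accounts for k times substrate, with 0.848 M of substrate at 1.00 h, and decay for the remainder.

Decay's constant over k gave K, the break-even substrate level at which making and decay take partner equally: 0.905 M. Both steps are first order in partner, so partner cancels from their ratio. Partner gone is then x + K ln(c/A), where x is target formed, c is substrate charged and A is substrate left. I ignored the side product, since Friday's target and substrate summed to 98.7%.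

Friday's partner lifetime, 1/s, was 3.65 h, shorter than the 6.0 h allowed, so I counted spring's partner as used up, making it the limiting reagent. With Friday's K, target near 80.0% books 3.06 M of the 3.00 M charged. The weak link was carrying K from 35 °C to 50 °C. I guessed 1.36 M for spring, and then target near 70.0% books 3.04 M. That figure near 70.0% is my own reckoning, and the forecast's number for spring, given next, differs from it.

The forecast chose spring: summer 43%, winter 3%, spring 60% (49% to 71%), dusk 38% (20% to 62%). Of spring it said “partner is exhausted”.

The flasks gave summer 43.0%, winter 2.74%, spring 71.2% and dusk 56.3%, so spring led.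

    substrate + partner → target (k = 0.00990 L mol⁻¹ min⁻¹, Ea = 70.0 kJ mol⁻¹)
    substrate + 2 partner → side product (k = 8.20 × 10⁻⁵ L² mol⁻² min⁻¹, Ea = 66.0 kJ mol⁻¹)
    partner → decomposed reagent (k = 0.0120 min⁻¹, Ea = 89.0 kJ mol⁻¹)
    (constants at 50 °C)

With 27.8% of spring's substrate left, my K for spring books 1.74 M of decomposed reagent, and spring held 1.53 M. The same quantity from winter's simulated amounts, Kw, is 0.238 M, less than Friday's K. The neighbour of winter charged with 0.80 M of substrate kept 97.1% of it, so Kw books 0.00690 M of decomposed reagent there. That neighbour held 0.00677 M after 6.00 h.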